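**Plan**

- Retrosynthesis: the three sulfate S–O bonds are cut first (back to geraldol, 3,7,4'-trihydroxy-3'-methoxyflavone), then the C3–O bond (back to a flavone), then ring C at O1–C8a, C4–C4a and O1–C2.
- Enabling feature (flavone numbering): O1 and the carbonyl carbon C4 sit on the adjacent ring A carbons C8a and C4a, and C2 carries ring B. An aryne across C4a–C8a can therefore take up the oxygen and the acyl carbon of one 3-arylpropiolic acid, whose alkyne becomes C2=C3.
- Forward: ring A is prepared as an ortho-silylaryl triflate (steps 1–4) and ring B as the arylpropiolic acid (steps 5–6). Ring C closes when the two are joined (step 7), followed by C3 hydroxylation, hydrogenolysis and trisulfation (steps 8–10).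
- Stereochemistry: the target has no stereocentre. The only orientation to control is that of addition to the aryne, steered by a chlorine at C5 that is later removed together with the benzyl groups.

Key step: step 7

Remark: the target is drawn as the free tris(hydrogen sulfate), so the route ends with a cold acid ion exchange of the pyridinium salt; the free acid is expected to keep best cold or as a salt.

**Step 1**
Reactants: 1 4-(benzyloxy)phenol
Product: 2 4-(benzyloxy)-2-chlorophenol
Conditions: SO2Cl2 (1.05 equiv), i-Bu2NH (cat.), toluene, 0 °C to rt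
Reagents that add atoms: sulfuryl chloride, O=S(=O)(Cl)Cl
Why: Electrophilic aromatic chlorination in which the free hydroxyl, the stronger donor and hydrogen-bonded to the amine catalyst, directs chlorine ortho to itself while the para position is blocked by the benzyloxy group.

**Step 2**
Reactants: 2 4-(benzyloxy)-2-chlorophenol
Product: 3 4-(benzyloxy)-2-bromo-6-chlorophenol
Conditions: NBS (1.05 equiv), i-Pr2NH (cat.), CH2Cl2, 0 °C
Reagents that add atoms: N-bromosuccinimide, O=C1CCC(=O)N1Br
Why: Amine-catalysed ortho-bromination of a phenol with NBS, the one remaining position ortho to the hydroxyl being the most activated site of the ring.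

**Step 3**
Reactants: 3 4-(benzyloxy)-2-bromo-6-chlorophenol
Product: 4 [4-(benzyloxy)-2-bromo-6-chlorophenoxy]trimethylsilane
Conditions: HMDS (1.2 equiv), THF, reflux; evaporate
Reagents that add atoms: hexamethyldisilazane, C[Si](C)(C)N[Si](C)(C)C
Why: O-silylation of a phenol by HMDS, driven by loss of ammonia, which places the silyl group where the next step can transfer it to carbon.

**Step 4**
Reactants: 4 [4-(benzyloxy)-2-bromo-6-chlorophenoxy]trimethylsilane
Product: 7 4-(benzyloxy)-2-chloro-6-(trimethylsilyl)phenyl trifluoromethanesulfonate, via aryllithium 5 (not isolated), via lithium 2-silylphenoxide 6 (not isolated)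
Conditions: n-BuLi (1.1 equiv), THF, −100 °C to −80 °C; Tf2O (1.2 equiv), −100 °C to −80 °C
Reagents that add atoms: trifluoromethanesulfonic anhydride, O=S(=O)(OS(=O)(=O)C(F)(F)F)C(F)(F)F
Why: Bromine–lithium exchange outruns any attack on the C–Cl bond or the benzyl ether at −100 °C, the ortho-lithiated aryl silyl ether undergoes the 1,3 O-to-C silyl shift (retro-Brook rearrangement) and the phenoxide is trapped by Tf2O, the standard entry to ortho-silylaryl triflates.

**Step 5**
Reactants: 8 4-(benzyloxy)-3-methoxybenzaldehyde (commercial O-benzylvanillin)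
Product: 9 1-(benzyloxy)-4-(2,2-dibromoethenyl)-2-methoxybenzene
Conditions: CBr4 (2 equiv), PPh3 (4 equiv), CH2Cl2, 0 °C
Reagents that add atoms: carbon tetrabromide, BrC(Br)(Br)Br
Why: Ramirez gem-dibromoolefination of an aromatic aldehyde by the ylide formed from CBr4 and PPh3, the first stage of the Corey–Fuchs homologation.

**Step 6**
Reactants: 9 1-(benzyloxy)-4-(2,2-dibromoethenyl)-2-methoxybenzene
Product: 11 3-[4-(benzyloxy)-3-methoxyphenyl]prop-2-ynoic acid, via lithium acetylide 10 (not isolated)
Conditions: n-BuLi (2.2 equiv), THF, −78 °C to 0 °C; CO2 (gas), −78 °C to rt; aq. HCl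
Reagents that add atoms: carbon dioxide, O=C=O
Why: Second stage of the Corey–Fuchs sequence, in which two equivalents of n-BuLi turn the dibromoalkene into the lithium acetylide (elimination and bromine–lithium exchange), which is carboxylated by CO2.

**Step 7**
Reactants: 7 4-(benzyloxy)-2-chloro-6-(trimethylsilyl)phenyl trifluoromethanesulfonate; 11 3-[4-(benzyloxy)-3-methoxyphenyl]prop-2-ynoic acid
Product: 14 7-(benzyloxy)-2-[4-(benzyloxy)-3-methoxyphenyl]-5-chloro-4H-chromen-4-one, via aryne 12 (not isolated), via ortho-hydroxyaryl ynone 13 (not isolated)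
Conditions: CsF (4 equiv), 7 (1.5 equiv), THF, 125 °C, sealed tube
Reagents that add atoms: none
Why: Fluoride removes the silyl group of 7 and triflate leaves to give aryne 12; the caesium carboxylate of 11 adds through oxygen to the aryne carbon that becomes C8a, the aryl anion at C4a attacks its own ester carbonyl through a four-membered alkoxide that collapses to the ortho-acyl phenoxide 13 (C8a–O1 and C4a–C4 formed), and this phenoxide adds to the β-carbon of the ynone to form O1–C2 before protonation at C3. The closest known reaction type is the fluoride-induced insertion of arynes into the C–O bond of carboxylic acids to give ortho-hydroxyaryl ketones, which with 3-arylpropiolic acids runs on to flavones. Ring C closes by a 6-endo-dig oxa-Michael addition. No stereocentre is formed. Two selectivities are needed: oxygen must bond to the aryne carbon remote from chlorine, which the chlorine next to the triple bond should secure by distorting the aryne and by stabilising inductively the negative charge developing at C4a, against only a weak opposite bias from the para benzyloxy group; and 6-endo must beat 5-exo closure, which the polarisation of the ynone towards its aryl-bearing β-carbon in an aprotic medium should favour.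

**Step 8**
Reactants: 14 7-(benzyloxy)-2-[4-(benzyloxy)-3-methoxyphenyl]-5-chloro-4H-chromen-4-one
Product: 16 7-(benzyloxy)-2-[4-(benzyloxy)-3-methoxyphenyl]-5-chloro-3-hydroxy-4H-chromen-4-one, via flavone 2,3-epoxide 15 (not isolated)
Conditions: DMDO (acetone solution, excess in portions), CH2Cl2, 0 °C to rt; then p-TsOH·H2O (cat.), CHCl3, rt
Reagents that add atoms: dimethyldioxirane, CC1(C)OO1
Why: Electrophilic epoxidation of the C2=C3 bond of a flavone by DMDO, then acid opening of the epoxide at C2 (cation stabilised by O1 and ring B) and loss of the C3 proton, the known route from flavones to 3-hydroxyflavones.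

**Step 9**
Reactants: 16 7-(benzyloxy)-2-[4-(benzyloxy)-3-methoxyphenyl]-5-chloro-3-hydroxy-4H-chromen-4-one
Product: 18 3,7-dihydroxy-2-(4-hydroxy-3-methoxyphenyl)-4H-chromen-4-one (geraldol), via 5-chlorogeraldol 17 (not isolated)
Conditions: H2 (1 atm), 10% Pd/C, THF–MeOH, rt; then Et3N (3 equiv), H2 (1 atm), rt
Reagents that add atoms: none
Why: Hydrogenolysis on Pd/C first cleaves the two aryl benzyl ethers under neutral conditions and, once Et3N is added to take up HCl, removes the carbonyl-activated C5 chlorine (base-promoted Pd/C hydrodechlorination), the amine being held back because nitrogen bases slow O-benzyl cleavage and the chelated flavonol C2=C3 bond not being reduced at 1 atm.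

**Step 10**
Reactants: 18 3,7-dihydroxy-2-(4-hydroxy-3-methoxyphenyl)-4H-chromen-4-one (geraldol)
Product: 20 2-[3-methoxy-4-(sulfooxy)phenyl]-4-oxo-4H-chromene-3,7-diyl bis(hydrogen sulfate), via tris(pyridinium) trisulfate 19 (not isolated)
Conditions: SO3·pyridine (12 equiv), pyridine–DMF, 60 °C; then sulfonated polystyrene resin (H+ form), H2O, 0 °C; freeze-dry
Reagents that add atoms: sulfur trioxide–pyridine complex, [O-]S(=O)(=O)[n+]1ccccc1
Why: O-sulfation of the 7- and 4'-phenols and of the enolic 3-hydroxyl by the SO3·pyridine complex (persulfation of flavonols is known and no unreactive 5-hydroxyl is present), after which the resin exchanges pyridinium for H+ to release the free half-esters.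

**Compound list**

1 | 4-(benzyloxy)phenol | Oc1ccc(OCc2ccccc2)cc1 | starting material
2 | 4-(benzyloxy)-2-chlorophenol | Oc1ccc(OCc2ccccc2)cc1Cl | intermediate
3 | 4-(benzyloxy)-2-bromo-6-chlorophenol | Oc1c(Cl)cc(OCc2ccccc2)cc1Br | intermediate
4 | [4-(benzyloxy)-2-bromo-6-chlorophenoxy]trimethylsilane | C[Si](C)(C)Oc1c(Cl)cc(OCc2ccccc2)cc1Br | intermediate
5 | [5-(benzyloxy)-3-chloro-2-(trimethylsilyloxy)phenyl]lithium | [Li]c1cc(OCc2ccccc2)cc(Cl)c1O[Si](C)(C)C | intermediate
6 | lithium 4-(benzyloxy)-2-chloro-6-(trimethylsilyl)phenoxide | [Li+].[O-]c1c(Cl)cc(OCc2ccccc2)cc1[Si](C)(C)C | intermediate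
7 | 4-(benzyloxy)-2-chloro-6-(trimethylsilyl)phenyl trifluoromethanesulfonate | C[Si](C)(C)c1cc(OCc2ccccc2)cc(Cl)c1OS(=O)(=O)C(F)(F)F | intermediate
8 | 4-(benzyloxy)-3-methoxybenzaldehyde | COc1cc(C=O)ccc1OCc1ccccc1 | starting material
9 | 1-(benzyloxy)-4-(2,2-dibromoethenyl)-2-methoxybenzene | COc1cc(C=C(Br)Br)ccc1OCc1ccccc1 | intermediate
10 | lithium [4-(benzyloxy)-3-methoxyphenyl]acetylide | [Li]C#Cc1ccc(OCc2ccccc2)c(OC)c1 | intermediate
11 | 3-[4-(benzyloxy)-3-methoxyphenyl]prop-2-ynoic acid | OC(=O)C#Cc1ccc(OCc2ccccc2)c(OC)c1 | intermediate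
12 | 5-(benzyloxy)-3-chlorobenzyne (5-(benzyloxy)-3-chloro-1,2-didehydrobenzene) | ClC1=CC(OCc2ccccc2)=CC#C1 | intermediate
13 | 1-[4-(benzyloxy)-2-chloro-6-hydroxyphenyl]-3-[4-(benzyloxy)-3-methoxyphenyl]prop-2-yn-1-one (present as its caesium phenoxide) | O=C(C#Cc1ccc(OCc2ccccc2)c(OC)c1)c1c(O)cc(OCc2ccccc2)cc1Cl | intermediate
14 | 7-(benzyloxy)-2-[4-(benzyloxy)-3-methoxyphenyl]-5-chloro-4H-chromen-4-one | O=c1cc(-c2ccc(OCc3ccccc3)c(OC)c2)oc2cc(OCc3ccccc3)cc(Cl)c12 | intermediate
15 | 7-(benzyloxy)-2-[4-(benzyloxy)-3-methoxyphenyl]-5-chloro-2,3-epoxy-2,3-dihydro-4H-chromen-4-one (racemic, cis-fused) | O=C1c2c(Cl)cc(OCc3ccccc3)cc2OC2(c3ccc(OCc4ccccc4)c(OC)c3)OC12 | intermediate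
16 | 7-(benzyloxy)-2-[4-(benzyloxy)-3-methoxyphenyl]-5-chloro-3-hydroxy-4H-chromen-4-one | O=c1c(O)c(-c2ccc(OCc3ccccc3)c(OC)c2)oc2cc(OCc3ccccc3)cc(Cl)c12 | intermediate
17 | 5-chloro-3,7-dihydroxy-2-(4-hydroxy-3-methoxyphenyl)-4H-chromen-4-one | COc1cc(-c2oc3cc(O)cc(Cl)c3c(=O)c2O)ccc1O | intermediate
18 | 3,7-dihydroxy-2-(4-hydroxy-3-methoxyphenyl)-4H-chromen-4-one (geraldol) | COc1cc(-c2oc3cc(O)ccc3c(=O)c2O)ccc1O | intermediate
19 | tris(pyridinium) 2-(3-methoxy-4-sulfonatooxyphenyl)-4-oxo-4H-chromene-3,7-diyl bis(sulfate) | COc1cc(-c2oc3cc(OS(=O)(=O)[O-])ccc3c(=O)c2OS(=O)(=O)[O-])ccc1OS(=O)(=O)[O-].c1cc[nH+]cc1.c1cc[nH+]cc1.c1cc[nH+]cc1 | intermediate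
20 | 2-[3-methoxy-4-(sulfooxy)phenyl]-4-oxo-4H-chromene-3,7-diyl bis(hydrogen sulfate) | COc1cc(-c2oc3cc(OS(=O)(=O)O)ccc3c(=O)c2OS(=O)(=O)O)ccc1OS(=O)(=O)O | target

**Count and risks**

Total step count: 10. Longest linear sequence: 8 steps (steps 1–4, then 7–10); steps 5–6 form the second branch.

Steps most likely to fail:

1. Step 7. Several processes could divert it: thermal decarboxylation of the caesium arylpropiolate before it captures the aryne, loss of chloride from the ortho-chloroaryl anion ahead of the acyl shift, addition to the aryne in the wrong orientation, or 5-exo closure of the phenoxide to an aurone. The fallback gives up the aryne and builds ring C by chalcone chemistry. Setting out from aldehyde 8, Claisen–Schmidt condensation with commercial 1-[4-(benzyloxy)-2-hydroxyphenyl]ethan-1-one (KOH, EtOH, rt) should give (E)-1-[4-(benzyloxy)-2-hydroxyphenyl]-3-[4-(benzyloxy)-3-methoxyphenyl]prop-2-en-1-one F1. Algar–Flynn–Oyamada oxidation (H2O2, NaOH, MeOH, 0 °C to rt) should convert it into 7-(benzyloxy)-2-[4-(benzyloxy)-3-methoxyphenyl]-3-hydroxy-4H-chromen-4-one F2, and hydrogenolysis (H2, 10% Pd/C, THF–MeOH, rt) comes back to the route at geraldol 18.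

2. Step 8. Epoxidation of the electron-poor C2=C3 bond may be slow enough for DMDO to oxidise the benzylic C–H bonds or the electron-rich ring B instead. The fallback brings the oxygen in through carbanion chemistry. Setting out from flavone 14, LiN(i-Pr)2 in THF at −78 °C should remove the C3 proton next to the carbonyl to give [7-(benzyloxy)-2-[4-(benzyloxy)-3-methoxyphenyl]-5-chloro-4-oxo-4H-chromen-3-yl]lithium F3. B(OMe)3 should trap it as dimethyl [7-(benzyloxy)-2-[4-(benzyloxy)-3-methoxyphenyl]-5-chloro-4-oxo-4H-chromen-3-yl]boronate F4, and oxidation of the C–B bond with H2O2 and AcOH comes back to the route at flavonol 16.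

3. Step 10. Sulfation may stall at the hydrogen-bonded, hindered 3-hydroxyl, and the free acid may lose sulfate by acid catalysis during isolation. The fallback introduces the sulfates as protected diesters that can be purified on silica. Setting out from geraldol 18, 2,2,2-trichloroethyl chlorosulfate with Et3N and DMAP in THF should give 2-[3-methoxy-4-[(2,2,2-trichloroethoxy)sulfonyloxy]phenyl]-4-oxo-4H-chromene-3,7-diyl bis(2,2,2-trichloroethyl sulfate) F5. Zn dust and HCO2NH4 in MeOH should remove the trichloroethyl groups to give triammonium 2-(3-methoxy-4-sulfonatooxyphenyl)-4-oxo-4H-chromene-3,7-diyl bis(sulfate) F6, and the cold H+ resin comes back to the route at target 20.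

**Further compounds**

F1 | step 7 | (E)-1-[4-(benzyloxy)-2-hydroxyphenyl]-3-[4-(benzyloxy)-3-methoxyphenyl]prop-2-en-1-one | O=C(/C=C/c1ccc(OCc2ccccc2)c(OC)c1)c1ccc(OCc2ccccc2)cc1O
F2 | step 7 | 7-(benzyloxy)-2-[4-(benzyloxy)-3-methoxyphenyl]-3-hydroxy-4H-chromen-4-one | O=c1c(O)c(-c2ccc(OCc3ccccc3)c(OC)c2)oc2cc(OCc3ccccc3)ccc12
F3 | step 8 | [7-(benzyloxy)-2-[4-(benzyloxy)-3-methoxyphenyl]-5-chloro-4-oxo-4H-chromen-3-yl]lithium | [Li]c1c(-c2ccc(OCc3ccccc3)c(OC)c2)oc2cc(OCc3ccccc3)cc(Cl)c2c1=O
F4 | step 8 | dimethyl [7-(benzyloxy)-2-[4-(benzyloxy)-3-methoxyphenyl]-5-chloro-4-oxo-4H-chromen-3-yl]boronate | COB(OC)c1c(-c2ccc(OCc3ccccc3)c(OC)c2)oc2cc(OCc3ccccc3)cc(Cl)c2c1=O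
F5 | step 10 | 2-[3-methoxy-4-[(2,2,2-trichloroethoxy)sulfonyloxy]phenyl]-4-oxo-4H-chromene-3,7-diyl bis(2,2,2-trichloroethyl sulfate) | COc1cc(-c2oc3cc(OS(=O)(=O)OCC(Cl)(Cl)Cl)ccc3c(=O)c2OS(=O)(=O)OCC(Cl)(Cl)Cl)ccc1OS(=O)(=O)OCC(Cl)(Cl)Cl
F6 | step 10 | triammonium 2-(3-methoxy-4-sulfonatooxyphenyl)-4-oxo-4H-chromene-3,7-diyl bis(sulfate) | COc1cc(-c2oc3cc(OS(=O)(=O)[O-])ccc3c(=O)c2OS(=O)(=O)[O-])ccc1OS(=O)(=O)[O-].[NH4+].[NH4+].[NH4+]
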